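**Plan**
Cuts: in the naphthoquinone unit, the two carbonyl-to-benzo-ring bonds C4–C4a and C1–C8a; then the vinyl C2–O bond to the naphthol; then the C3–prenyl bond of the naphthoate.
Enabling feature: the quinone carbons C1(=O)–C2(OAr)=C3H–C4(=O) are a semisquarate C4 unit at the right oxidation level. The fused benzo ring is unsubstituted, so it is a phenyl group with two equivalent ortho carbons.
Forward order: C3-prenylation of methyl 1,4-dihydroxy-2-naphthoate; diisopropyl squarate to semisquaric chloride; attachment of the four-membered ring at the free C4–OH; phenyllithium addition to give a 4-hydroxy-4-phenylcyclobutenone.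
Rings: both naphthoate rings, the phenyl ring and the temporary cyclobutene ring are bought. The quinone ring is the only ring closed and comes last, by 4π opening and 6π closure that consumes the four-membered helper ring, followed by dehydrogenation.
Stereochemistry: the target has no stereocentre. The transient stereocentres are racemic and are erased in the key step.

Key step: step 7

Assumption: rubioncolin C as drawn has no stereocentre, no stereogenic double bond and no configurationally stable axis, so no enantiomer has to be selected and only the constitution must be matched.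

Step 1
Reactants: 1 methyl 1,4-dihydroxynaphthalene-2-carboxylate; 2 2-methylbut-3-en-2-ol
Product: 3 methyl 1,4-dihydroxy-3-(3-methylbut-2-en-1-yl)naphthalene-2-carboxylate
Conditions: BF3·OEt2 (cat.), 1,4-dioxane, rt to 50 °C, Ar
Reagents that add atoms: none
Why: Friedel–Crafts-type allylic alkylation as used for prenylated naphthohydroquinones: the dimethylallyl cation released from 2 should be attacked at its unhindered CH2 terminus by C3, the only free position of the hydroquinone ring and ortho to the C4 hydroxyl, and no stereocentre is formed.

Step 2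
Reactants: 4 3,4-diisopropoxycyclobut-3-ene-1,2-dione (diisopropyl squarate)
Product: 6 3-isopropoxycyclobut-3-ene-1,2-dione, via hydroxycyclobutenone 5 (not isolated)
Conditions: LiAlH(OtBu)3, THF, −78 to −20 °C; then 6 M aq HCl, CH2Cl2, rt
Reagents that add atoms: none
Why: Bulky-hydride 1,2-reduction of one squarate carbonyl should give racemic carbinol 5, and acid then causes the usual allylic transposition of squarate adducts (ionisation at C4, water at C2, loss of isopropanol), which erases the stereocentre and leaves the C–H semisquarate.

Step 3
Reactants: 6 3-isopropoxycyclobut-3-ene-1,2-dione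
Product: 7 3-hydroxycyclobut-3-ene-1,2-dione (semisquaric acid)
Conditions: 3 M aq HCl, THF, 50 °C
Reagents that add atoms: water, O
Why: Acid-catalysed hydrolysis of a vinylogous ester (addition–elimination of water at the alkoxy-bearing ring carbon) should free the strongly acidic vinylogous acid, and no stereocentre is involved.

Step 4
Reactants: 7 3-hydroxycyclobut-3-ene-1,2-dione
Product: 8 3-chlorocyclobut-3-ene-1,2-dione (semisquaric chloride)
Conditions: (COCl)2, DMF (cat.), CH2Cl2, 0 °C to rt
Reagents that add atoms: oxalyl chloride, O=C(Cl)C(=O)Cl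
Why: Vilsmeier-type chlorination of a vinylogous carboxylic acid, the reaction that also turns squaric acid into its dichloride, should give the vinylogous acid chloride beside volatile co-products only.

Step 5
Reactants: 3 methyl 1,4-dihydroxy-3-(3-methylbut-2-en-1-yl)naphthalene-2-carboxylate; 8 3-chlorocyclobut-3-ene-1,2-dione
Product: 9 methyl 4-[(3,4-dioxocyclobut-1-en-1-yl)oxy]-1-hydroxy-3-(3-methylbut-2-en-1-yl)naphthalene-2-carboxylate
Conditions: 2,6-lutidine, CH2Cl2, −78 to 0 °C, Ar
Reagents that add atoms: none
Why: Vinylogous O-acylation by addition–elimination at the chlorine-bearing carbon: the small, very electrophilic four-membered ring should reach the flanked C4 hydroxyl, whereas the C1 hydroxyl is held in a hydrogen bond to the ester and should stay free, in line with the known 4-O-selective alkylation and acylation of 1,4-dihydroxy-2-naphthoates.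

Step 6
Reactants: 9 methyl 4-[(3,4-dioxocyclobut-1-en-1-yl)oxy]-1-hydroxy-3-(3-methylbut-2-en-1-yl)naphthalene-2-carboxylate; 10 phenyllithium
Product: 11 (±)-methyl 1-hydroxy-4-[(4-hydroxy-3-oxo-4-phenylcyclobut-1-en-1-yl)oxy]-3-(3-methylbut-2-en-1-yl)naphthalene-2-carboxylate
Conditions: 10 (2.1 equiv), THF, −78 °C; then sat. aq NH4Cl, −78 °C to rt
Reagents that add atoms: none
Why: 1,2-Addition of an organolithium to a cyclobutenedione: the first equivalent of 10 deprotonates the naphthol (which also deactivates the doubly ortho-flanked ester), the second should add at −78 °C to the ketone-like carbonyl next to the aryloxy carbon rather than to the vinylogous ester carbonyl, the new carbinol centre arises as a racemate and is erased in step 7, and the regioisomeric adduct would lead to the same quinone.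

Step 7
Reactants: 11 (±)-methyl 1-hydroxy-4-[(4-hydroxy-3-oxo-4-phenylcyclobut-1-en-1-yl)oxy]-3-(3-methylbut-2-en-1-yl)naphthalene-2-carboxylate
Product: 15 rubioncolin C, via dienylketene 12 (not isolated), via dihydronaphthalenone 13 (not isolated), via hydroquinone 14 (not isolated)
Conditions: p-xylene (degassed, dilute), 138 °C; then Ag2O, rt
Reagents that add atoms: none
Why: Heating should open the strained cyclobutenone of 11 by a conrotatory 4π electrocyclic reaction in which the donor hydroxyl turns outward and the phenyl inward, so that dienylketene 12 arises with its ketene carbon next to an ortho carbon of the phenyl ring. A disrotatory 6π electrocyclisation then joins these two carbons (bond C4–C4a of the quinone) and closes the six-membered ring as 13, whose C4a hydrogen shifts to oxygen to give the aromatic hydroquinone 14, from which Ag2O takes two hydrogens to give 15. The closest known reaction type is the Moore rearrangement of 4-aryl-4-hydroxycyclobutenones to annulated hydroquinones and quinones. The one ring that is closed forms in the electrocyclic mode, all six ring atoms being the termini and inner atoms of the triene, not by an ionic exo or endo attack. No stereocentre remains, since the carbinol centre of 11 and C4a of 13 both become sp2. The step needs torquoselectivity, secured by the hydroxyl donor; site selectivity, which is no issue because the two ortho carbons are equivalent; and chemoselectivity, which rests on the closeness of phenyl and ketene outrunning capture by the chelated naphthol or the remote prenyl alkene, while Ag2O should leave the para-blocked, hydrogen-bonded naphthol alone.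

**Compound list**
1 | methyl 1,4-dihydroxynaphthalene-2-carboxylate | COC(=O)c1cc(O)c2ccccc2c1O | starting material
2 | 2-methylbut-3-en-2-ol | CC(C)(O)C=C | starting material
3 | methyl 1,4-dihydroxy-3-(3-methylbut-2-en-1-yl)naphthalene-2-carboxylate | COC(=O)c1c(CC=C(C)C)c(O)c2ccccc2c1O | intermediate
4 | 3,4-diisopropoxycyclobut-3-ene-1,2-dione (diisopropyl squarate) | CC(C)OC1=C(OC(C)C)C(=O)C1=O | starting material
5 | (±)-4-hydroxy-2,3-diisopropoxycyclobut-2-en-1-one (racemic, not isolated) | CC(C)OC1=C(OC(C)C)C(=O)C1O | intermediate
6 | 3-isopropoxycyclobut-3-ene-1,2-dione | CC(C)OC1=CC(=O)C1=O | intermediate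
7 | 3-hydroxycyclobut-3-ene-1,2-dione (semisquaric acid) | OC1=CC(=O)C1=O | intermediate
8 | 3-chlorocyclobut-3-ene-1,2-dione (semisquaric chloride) | ClC1=CC(=O)C1=O | intermediate
9 | methyl 4-[(3,4-dioxocyclobut-1-en-1-yl)oxy]-1-hydroxy-3-(3-methylbut-2-en-1-yl)naphthalene-2-carboxylate | COC(=O)c1c(CC=C(C)C)c(OC2=CC(=O)C2=O)c3ccccc3c1O | intermediate
10 | phenyllithium | [Li]c1ccccc1 | starting material
11 | (±)-methyl 1-hydroxy-4-[(4-hydroxy-3-oxo-4-phenylcyclobut-1-en-1-yl)oxy]-3-(3-methylbut-2-en-1-yl)naphthalene-2-carboxylate (racemic) | COC(=O)c1c(CC=C(C)C)c(OC2=CC(=O)C2(O)c3ccccc3)c4ccccc4c1O | intermediate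
12 | methyl 1-hydroxy-4-{[(1Z)-1-hydroxy-4-oxo-1-phenylbuta-1,3-dien-2-yl]oxy}-3-(3-methylbut-2-en-1-yl)naphthalene-2-carboxylate (dienylketene, phenyl cis to the ketenyl group, not isolated) | COC(=O)c1c(CC=C(C)C)c(O/C(C=C=O)=C(\O)c2ccccc2)c3ccccc3c1O | intermediate
13 | (±)-methyl 1-hydroxy-4-[(1-hydroxy-4-oxo-4,4a-dihydronaphthalen-2-yl)oxy]-3-(3-methylbut-2-en-1-yl)naphthalene-2-carboxylate (racemic, not isolated) | COC(=O)c1c(CC=C(C)C)c(OC2=CC(=O)C3C=CC=CC3=C2O)c4ccccc4c1O | intermediate
14 | methyl 4-[(1,4-dihydroxynaphthalen-2-yl)oxy]-1-hydroxy-3-(3-methylbut-2-en-1-yl)naphthalene-2-carboxylate (not isolated) | COC(=O)c1c(CC=C(C)C)c(Oc2cc(O)c3ccccc3c2O)c4ccccc4c1O | intermediate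
15 | rubioncolin C, methyl 4-[(1,4-dioxo-1,4-dihydronaphthalen-2-yl)oxy]-1-hydroxy-3-(3-methylbut-2-en-1-yl)naphthalene-2-carboxylate | COC(=O)c1c(CC=C(C)C)c(OC2=CC(=O)c3ccccc3C2=O)c4ccccc4c1O | target

Total steps: 7. Longest linear sequence: 6 steps (4 → 6 → 7 → 8 → 9 → 11 → 15).

**Steps most likely to fail**

First, step 6. What may go wrong:
- Conjugate addition–elimination at the aryloxy-bearing ring carbon, with expulsion of the naphthoxide.
- Acyl transfer started by the lithium naphthoxide that forms first.
- Attack of the excess organolithium on the ester.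

The fallback sets out from 9 and comes back at 11. It removes the acidic proton with a protecting group, so only one equivalent of nucleophile is present and no naphthoxide arises. TBSOTf and 2,6-lutidine in CH2Cl2 at −78 to 0 °C should give the silyl ether methyl 1-[(tert-butyldimethylsilyl)oxy]-4-[(3,4-dioxocyclobut-1-en-1-yl)oxy]-3-(3-methylbut-2-en-1-yl)naphthalene-2-carboxylate F1. Phenyllithium (1.05 equiv, THF, −78 °C, NH4Cl quench) should then give the racemic carbinol methyl 1-[(tert-butyldimethylsilyl)oxy]-4-[(4-hydroxy-3-oxo-4-phenylcyclobut-1-en-1-yl)oxy]-3-(3-methylbut-2-en-1-yl)naphthalene-2-carboxylate F2. HF·pyridine in THF at 0 °C should remove the silyl group and return 11.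

Second, step 5. What may go wrong:
- Self-condensation or hydrolysis of the small chloride before the hindered hydroxyl attacks.
- Acylation of both hydroxyls.
- Hydrolytic loss of the activated vinylogous aryl ester during isolation.

The fallback sets out from 3 and comes back at 9. It uses a sturdier C4 building block in which a chlorine stands in for the ring hydrogen and is removed afterwards. Commercial squaric acid with oxalyl chloride and catalytic DMF should give 3,4-dichlorocyclobut-3-ene-1,2-dione F3. One equivalent of 3 with 2,6-lutidine in CH2Cl2 at −78 °C should replace one chlorine and give methyl 4-[(2-chloro-3,4-dioxocyclobut-1-en-1-yl)oxy]-1-hydroxy-3-(3-methylbut-2-en-1-yl)naphthalene-2-carboxylate F4. Bu3SnH with catalytic Pd(PPh3)4 in THF at rt is the palladium-catalysed tin hydride reduction of acyl chlorides, applied here to the vinylogous acid chloride. It should exchange the remaining chlorine for hydrogen and return 9.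

Third, step 1. What may go wrong:
- Acid-induced ring closure of the new prenyl group onto the neighbouring C4 hydroxyl.
- O-alkylation.
- Sluggish attack because the ester deactivates the ring.

The fallback sets out from 1 and comes back at 3. It is acid-free and delivers the prenyl group by a sigmatropic shift instead of a cation. A Tsuji–Trost O-allylation of the free C4 hydroxyl with tert-butyl 2-methylbut-3-en-2-yl carbonate and catalytic Pd(PPh3)4 in THF at 0 °C should give the 1,1-dimethylallyl ether methyl 1-hydroxy-4-[(2-methylbut-3-en-2-yl)oxy]naphthalene-2-carboxylate F5. Heating in toluene at 80–110 °C should trigger the aromatic Claisen rearrangement to C3, the only open ortho position. The allyl inversion turns the 1,1-dimethylallyl group into the 3-methylbut-2-enyl group, and rearomatisation returns 3.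

Further compounds
F1 | step 6 | methyl 1-[(tert-butyldimethylsilyl)oxy]-4-[(3,4-dioxocyclobut-1-en-1-yl)oxy]-3-(3-methylbut-2-en-1-yl)naphthalene-2-carboxylate | COC(=O)c1c(CC=C(C)C)c(OC2=CC(=O)C2=O)c3ccccc3c1O[Si](C)(C)C(C)(C)C
F2 | step 6 | (±)-methyl 1-[(tert-butyldimethylsilyl)oxy]-4-[(4-hydroxy-3-oxo-4-phenylcyclobut-1-en-1-yl)oxy]-3-(3-methylbut-2-en-1-yl)naphthalene-2-carboxylate | COC(=O)c1c(CC=C(C)C)c(OC2=CC(=O)C2(O)c3ccccc3)c4ccccc4c1O[Si](C)(C)C(C)(C)C
F3 | step 5 | 3,4-dichlorocyclobut-3-ene-1,2-dione | ClC1=C(Cl)C(=O)C1=O
F4 | step 5 | methyl 4-[(2-chloro-3,4-dioxocyclobut-1-en-1-yl)oxy]-1-hydroxy-3-(3-methylbut-2-en-1-yl)naphthalene-2-carboxylate | COC(=O)c1c(CC=C(C)C)c(OC2=C(Cl)C(=O)C2=O)c3ccccc3c1O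
F5 | step 1 | methyl 1-hydroxy-4-[(2-methylbut-3-en-2-yl)oxy]naphthalene-2-carboxylate | COC(=O)c1cc(OC(C)(C)C=C)c2ccccc2c1O
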